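**Overview**

- Cuts: both 4Z alkenes are traced back to ring alkynes. The 20-membered ring is then opened at the C3–C4 (sp2–sp) bond of the arm without the C2 methyl, the chain at the matching C3–C4 bond of the methylated arm and at both ester C1–O bonds. This leaves two (Z)-3-iodoacrylic acids and two copies of one C4–C10 alkynol.
- Enabling feature: each half of the diolide ring holds a (2Z,4Z)-dienoate from C1 to C5 whose C4=C5 alkene is the cis-reduction product of an alkyne, so C3 can be an iodide-bearing sp2 carbon and C4 a terminal alkyne carbon. Beyond C4 the halves are identical (C8 methyl, C9 carbinol, C10 methylene on C5 of the oxazole ring).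
- The alkynol is cut at C5–C6 (acetylide alkylation), at the oxazole ring (two bonds, from an aldehyde and TosMIC) and at C8–C9 (crotylboration).
- Forward order: crotylboration, chain extension, oxazole ring closure; then ester, intermolecular Sonogashira coupling, ester; the 20-membered ring closes last by intramolecular Sonogashira coupling, and both ring alkynes are then reduced in one operation.
- Stereochemistry: C8 and C9 of both halves come from one Brown (Z)-crotylboration (syn, reagent control). The two 2Z alkenes come from Z-vinyl iodides of fixed geometry, and the two 4Z alkenes from syn semireduction of the alkynes.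

Key step: step 18

Remark: each half is numbered from its ester carbonyl (C1) to the carbinol carbon (C9), with C10 the methylene that carries the oxazole. The crotylborane made from (−)-Ipc2BOMe (the antipode derived from (+)-α-pinene) is assumed to attack the Si face of the aldehyde; if the opposite sense were found, the other antipode would be used.

**Route**

Step 1
Reactants: 1 3-(tert-butyldimethylsilyloxy)propanal; 2 cis-2-butene
Product: 7 (3R,4R)-1-(tert-butyldimethylsilyloxy)-4-methylhex-5-en-3-ol, via (Z)-crotylpotassium 3 (not isolated), via potassium crotyl(methoxy)diisopinocampheylborate 4 (not isolated), via (Z)-crotyldiisopinocampheylborane 5 (not isolated), via diisopinocampheylborinate of the adduct 6 (not isolated)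
Conditions: 2, KOtBu, n-BuLi, THF, −78 to −45 °C; (−)-Ipc2BOMe, −78 °C; BF3·OEt2; then 1, −78 °C; NaOH, H2O2, 0 °C to rt
Reagents that add atoms: none
Why: Brown asymmetric crotylboration, in which the Z-crotylborane reacts through a closed chair (Zimmerman–Traxler) transition state so that the Z geometry gives the syn relationship of the future C8 methyl and C9 hydroxyl, while the isopinocampheyl ligands direct attack to the Si face of the aldehyde and should give the 3R,4R isomer.

Step 2
Reactants: 7 (3R,4R)-1-(tert-butyldimethylsilyloxy)-4-methylhex-5-en-3-ol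
Product: 8 (3R,4R)-1,3-bis(tert-butyldimethylsilyloxy)-4-methylhex-5-ene
Conditions: TBSOTf, 2,6-lutidine, CH2Cl2, −78 to 0 °C
Reagents that add atoms: tert-butyldimethylsilyl triflate, CC(C)(C)[Si](C)(C)OS(=O)(=O)C(F)(F)F
Why: silyl ether formation with the reactive triflate should cap the hindered secondary hydroxyl, which then stays masked through the borane, iodide, acetylide and base steps.

Step 3
Reactants: 8 (3R,4R)-1,3-bis(tert-butyldimethylsilyloxy)-4-methylhex-5-ene
Product: 10 (3R,4R)-4,6-bis(tert-butyldimethylsilyloxy)-3-methylhexan-1-ol, via B-alkyl-9-borabicyclo[3.3.1]nonane 9 (not isolated)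
Conditions: 9-BBN, THF, 0 °C to rt; then NaOH, H2O2, 0 °C
Reagents that add atoms: hydrogen peroxide, OO
Why: hydroboration–oxidation with the bulky borane should place boron on the terminal carbon of the vinyl group (anti-Markovnikov) and touches no stereocentre.

Step 4
Reactants: 10 (3R,4R)-4,6-bis(tert-butyldimethylsilyloxy)-3-methylhexan-1-ol
Product: 11 (3R,4R)-4,6-bis(tert-butyldimethylsilyloxy)-1-iodo-3-methylhexane
Conditions: I2, PPh3, imidazole, CH2Cl2, 0 °C to rt
Reagents that add atoms: iodine, II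
Why: Appel-type iodination, in which the alkoxyphosphonium ion of the unhindered primary alcohol is displaced by iodide in an SN2 step while imidazole keeps the medium neutral for the silyl ethers.

Step 5
Reactants: 11 (3R,4R)-4,6-bis(tert-butyldimethylsilyloxy)-1-iodo-3-methylhexane; 12 (triisopropylsilyl)acetylene
Product: 14 (5R,6R)-6,8-bis(tert-butyldimethylsilyloxy)-5-methyl-1-(triisopropylsilyl)oct-1-yne, via lithium (triisopropylsilyl)acetylide 13 (not isolated)
Conditions: 12, n-BuLi, THF, −78 to 0 °C; then 11, DMPU, −78 °C to rt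
Reagents that add atoms: none
Why: acetylide alkylation (SN2) at the primary iodide should form the C5–C6 bond, with the bulky silyl group blocking the second alkyne terminus for the later steps.

Step 6
Reactants: 14 (5R,6R)-6,8-bis(tert-butyldimethylsilyloxy)-5-methyl-1-(triisopropylsilyl)oct-1-yne
Product: 15 (3R,4R)-3-(tert-butyldimethylsilyloxy)-4-methyl-8-(triisopropylsilyl)oct-7-yn-1-ol
Conditions: camphorsulfonic acid (cat.), MeOH/CH2Cl2 (1:1), 0 °C
Reagents that add atoms: none
Why: selective acid-catalysed methanolysis, which should be much faster at the unhindered primary silyl ether than at the secondary one next to the methyl branch, and leaves the alkynylsilane alone.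

Step 7
Reactants: 15 (3R,4R)-3-(tert-butyldimethylsilyloxy)-4-methyl-8-(triisopropylsilyl)oct-7-yn-1-ol
Product: 16 (3R,4R)-3-(tert-butyldimethylsilyloxy)-4-methyl-8-(triisopropylsilyl)oct-7-ynal
Conditions: Dess–Martin periodinane, CH2Cl2, 0 °C to rt
Reagents that add atoms: none
Why: Dess–Martin oxidation stops at the aldehyde and is non-basic, so β-elimination of the silyloxy group should not occur.

Step 8
Reactants: 16 (3R,4R)-3-(tert-butyldimethylsilyloxy)-4-methyl-8-(triisopropylsilyl)oct-7-ynal
Product: 18 5-[(2R,3R)-2-(tert-butyldimethylsilyloxy)-3-methyl-7-(triisopropylsilyl)hept-6-yn-1-yl]oxazole, via 4-tosyl-4,5-dihydrooxazole adduct 17 (not isolated)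
Conditions: TosMIC, K2CO3, MeOH, rt then reflux
Reagents that add atoms: p-toluenesulfonylmethyl isocyanide (TosMIC), Cc1ccc(cc1)S(=O)(=O)C[N+]#[C-]
Why: van Leusen oxazole synthesis, in which the isocyanide anion adds to the aldehyde, the alkoxide closes onto the isocyanide carbon (5-endo-dig) and loss of p-toluenesulfinate aromatises the ring, so that the aldehyde gives C5 and the ring oxygen and the reagent gives C4, the nitrogen and C2.

Step 9
Reactants: 18 5-[(2R,3R)-2-(tert-butyldimethylsilyloxy)-3-methyl-7-(triisopropylsilyl)hept-6-yn-1-yl]oxazole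
Product: 19 (2R,3R)-3-methyl-1-(oxazol-5-yl)-7-(triisopropylsilyl)hept-6-yn-2-ol
Conditions: HF·pyridine, pyridine, THF, 0 °C to rt
Reagents that add atoms: none
Why: selective desilylation, since acidic fluoride cleaves the silicon–oxygen bond of the silyl ether but should leave the carbon–silicon bond of the hindered alkynylsilane.

Step 10
Reactants: 18 5-[(2R,3R)-2-(tert-butyldimethylsilyloxy)-3-methyl-7-(triisopropylsilyl)hept-6-yn-1-yl]oxazole
Product: 20 (2R,3R)-3-methyl-1-(oxazol-5-yl)hept-6-yn-2-ol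
Conditions: TBAF (excess), THF, 0 °C to rt
Reagents that add atoms: none
Why: global desilylation, since basic fluoride should cleave both the silyl ether and the alkynylsilane and so give the second coupling partner from the same intermediate.

Step 11
Reactants: 21 propargyl alcohol
Product: 23 (Z)-3-iodo-2-methylprop-2-en-1-ol, via bis(bromomagnesium) vinyl alkoxide 22 (not isolated)
Conditions: MeMgBr (2.5 equiv), CuI (10 mol%), THF, −10 °C to rt; then I2, −78 °C to rt
Reagents that add atoms: methylmagnesium bromide, C[Mg]Br; iodine, II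
Why: copper-catalysed anti-carbomagnesiation of the propargylic alkoxide puts the methyl group on C2 and magnesium on C3 cis to the CH2O group through a chelate, and iodinolysis with retention should give the Z iodide only.

Step 12
Reactants: 23 (Z)-3-iodo-2-methylprop-2-en-1-ol
Product: 24 (Z)-3-iodo-2-methylacrylaldehyde
Conditions: MnO2, CH2Cl2, rt
Reagents that add atoms: none
Why: allylic oxidation on MnO2 is neutral and heterogeneous, so the Z geometry and the vinyl iodide should be kept.

Step 13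
Reactants: 24 (Z)-3-iodo-2-methylacrylaldehyde
Product: 25 (Z)-3-iodo-2-methylacrylic acid
Conditions: NaClO2, NaH2PO4, 2-methyl-2-butene, t-BuOH/H2O, 0 °C to rt
Reagents that add atoms: sodium chlorite, [Na+].[O-]Cl=O
Why: Pinnick oxidation is buffered and mild and the alkene scavenger removes hypochlorous acid, so the enal should go to the acid without attack on the vinyl iodide or loss of geometry.

Step 14
Reactants: 19 (2R,3R)-3-methyl-1-(oxazol-5-yl)-7-(triisopropylsilyl)hept-6-yn-2-ol; 25 (Z)-3-iodo-2-methylacrylic acid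
Product: 27 (2R,3R)-3-methyl-1-(oxazol-5-yl)-7-(triisopropylsilyl)hept-6-yn-2-yl (Z)-3-iodo-2-methylacrylate, via (Z)-3-iodo-2-methylacryloyl chloride 26 (not isolated)
Conditions: 25, 1-chloro-N,N,2-trimethylpropenylamine, CH2Cl2, 0 °C to rt; then 19, pyridine, 0 °C to rt
Reagents that add atoms: none
Why: esterification through an acid chloride made under neutral conditions avoids acid and strong nucleophilic catalysts that could add to C3, so the Z iodide should be retained, and the C9 configuration is untouched because its carbon–oxygen bond is not broken.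

Step 15
Reactants: 27 (2R,3R)-3-methyl-1-(oxazol-5-yl)-7-(triisopropylsilyl)hept-6-yn-2-yl (Z)-3-iodo-2-methylacrylate; 20 (2R,3R)-3-methyl-1-(oxazol-5-yl)hept-6-yn-2-ol
Product: 28 (2R,3R)-3-methyl-1-(oxazol-5-yl)-7-(triisopropylsilyl)hept-6-yn-2-yl (2Z,8R,9R)-9-hydroxy-2,8-dimethyl-10-(oxazol-5-yl)dec-2-en-4-ynoate
Conditions: Pd(PPh3)4 (5 mol%), CuI (10 mol%), iPr2NH, THF (degassed), rt
Reagents that add atoms: none
Why: Sonogashira coupling of the Z-vinyl iodide with the only terminal alkyne present should form the C3–C4 bond of the methylated arm with retention of geometry, the free hydroxyl and the oxazoles being tolerated and the silyl-capped alkyne being unable to couple.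

Step 16
Reactants: 28 (2R,3R)-3-methyl-1-(oxazol-5-yl)-7-(triisopropylsilyl)hept-6-yn-2-yl (2Z,8R,9R)-9-hydroxy-2,8-dimethyl-10-(oxazol-5-yl)dec-2-en-4-ynoate
Product: 29 (2R,3R)-3-methyl-1-(oxazol-5-yl)hept-6-yn-2-yl (2Z,8R,9R)-9-hydroxy-2,8-dimethyl-10-(oxazol-5-yl)dec-2-en-4-ynoate
Conditions: TBAF, AcOH, THF, 0 °C to rt
Reagents that add atoms: none
Why: fluoride-induced protodesilylation of the alkynylsilane, buffered with acetic acid so that no free alkoxide can cause acyl transfer or add to the enynoate.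

Step 17
Reactants: 29 (2R,3R)-3-methyl-1-(oxazol-5-yl)hept-6-yn-2-yl (2Z,8R,9R)-9-hydroxy-2,8-dimethyl-10-(oxazol-5-yl)dec-2-en-4-ynoate; 30 (Z)-3-iodoacrylic acid
Product: 31 (2R,3R)-3-methyl-1-(oxazol-5-yl)hept-6-yn-2-yl (2Z,8R,9R)-9-[(Z)-3-iodoacryloyloxy]-2,8-dimethyl-10-(oxazol-5-yl)dec-2-en-4-ynoate
Conditions: DIC, DMAP (10 mol%), CH2Cl2, −20 to 0 °C
Reagents that add atoms: none
Why: Steglich-type carbodiimide esterification of the C9 hydroxyl, in which low temperature and only catalytic DMAP should limit addition–elimination at C3 and so keep the Z iodide.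

Step 18
Reactants: 31 (2R,3R)-3-methyl-1-(oxazol-5-yl)hept-6-yn-2-yl (2Z,8R,9R)-9-[(Z)-3-iodoacryloyloxy]-2,8-dimethyl-10-(oxazol-5-yl)dec-2-en-4-ynoate
Product: 32 (3Z,9R,10R,13Z,19R,20R)-3,9,19-trimethyl-10,20-bis(oxazol-5-ylmethyl)-1,11-dioxacycloicosa-3,13-diene-5,15-diyne-2,12-dione
Conditions: Pd(PPh3)4 (20 mol%), CuI (40 mol%), iPr2NH, THF (degassed, argon), rt; 31 added by syringe pump to a final concentration near 1 mM
Reagents that add atoms: none
Why: Sonogashira coupling run intramolecularly: zerovalent palladium inserts with retention into the carbon–iodine bond at C3 of the Z-iodoacrylate, the alkynylcopper formed from the terminal alkyne, CuI and the amine transfers its alkynyl group, and reductive elimination joins C3 (sp2) to C4 (sp) of the unmethylated arm. The closest known reaction type is the palladium/copper macrocyclisation of an ω-alkynyl (Z)-3-iodoacrylate ester to a macrocyclic Z-enynoate. The 20-membered diolide ring closes by end-to-end union of the two chain termini, both carbons of the new bond becoming ring members and the alkyne lying inside the ring. No stereocentre is formed; the 2Z geometry of this arm is fixed by the iodide and carried through because oxidative addition and reductive elimination are stereoretentive. Ring closure has to win over chain growth and over oxidative alkyne dimerisation: each molecule has exactly one iodide and one terminal alkyne, the iodoacrylate reacts with the catalyst at room temperature so that slow addition keeps the free substrate very dilute, and oxygen is excluded. Because both esters were made from iodoacrylic acids, no dienoic acid is ever activated and the Z alkenes cannot isomerise at an acylation stage.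

Step 19
Reactants: 32 (3Z,9R,10R,13Z,19R,20R)-3,9,19-trimethyl-10,20-bis(oxazol-5-ylmethyl)-1,11-dioxacycloicosa-3,13-diene-5,15-diyne-2,12-dione
Product: 33 (3Z,5Z,9R,10R,13Z,15Z,19R,20R)-3,9,19-trimethyl-10,20-bis(oxazol-5-ylmethyl)-1,11-dioxacycloicosa-3,5,13,15-tetraene-2,12-dione
Conditions: Zn dust (pre-activated with Cu(OAc)2 and AgNO3), MeOH/H2O (1:1), rt to 45 °C
Reagents that add atoms: none
Why: zinc (copper/silver couple) semireduction of conjugated enynes delivers both hydrogens to the same face of each activated alkyne, which should give the two 4Z alkenes in one operation without touching the enoate alkenes, the esters or the oxazoles.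

**Compound list**

1 | 3-(tert-butyldimethylsilyloxy)propanal | O=CCCO[Si](C)(C)C(C)(C)C | starting material
2 | cis-2-butene | C/C=C\C | starting material
3 | (Z)-but-2-en-1-ylpotassium | [K+].C/C=C\[CH2-] | intermediate
4 | potassium (Z)-crotyl(methoxy)diisopinocampheylborate | [K+].CO[B-](C/C=C\C)([C@@H]1C[C@@H]2C[C@H]([C@H]1C)C2(C)C)[C@@H]1C[C@@H]2C[C@H]([C@H]1C)C2(C)C | intermediate
5 | (Z)-crotyldiisopinocampheylborane | C/C=C\CB([C@@H]1C[C@@H]2C[C@H]([C@H]1C)C2(C)C)[C@@H]1C[C@@H]2C[C@H]([C@H]1C)C2(C)C | intermediate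
6 | diisopinocampheylborinate of (3R,4R)-1-(tert-butyldimethylsilyloxy)-4-methylhex-5-en-3-ol | C=C[C@@H](C)[C@@H](CCO[Si](C)(C)C(C)(C)C)OB([C@@H]1C[C@@H]2C[C@H]([C@H]1C)C2(C)C)[C@@H]1C[C@@H]2C[C@H]([C@H]1C)C2(C)C | intermediate
7 | (3R,4R)-1-(tert-butyldimethylsilyloxy)-4-methylhex-5-en-3-ol | C=C[C@@H](C)[C@@H](CCO[Si](C)(C)C(C)(C)C)O | intermediate
8 | (3R,4R)-1,3-bis(tert-butyldimethylsilyloxy)-4-methylhex-5-ene | C=C[C@@H](C)[C@@H](CCO[Si](C)(C)C(C)(C)C)O[Si](C)(C)C(C)(C)C | intermediate
9 | 9-[(3R,4R)-4,6-bis(tert-butyldimethylsilyloxy)-3-methylhexyl]-9-borabicyclo[3.3.1]nonane | C1CCC2CCCC1B2CC[C@@H](C)[C@@H](CCO[Si](C)(C)C(C)(C)C)O[Si](C)(C)C(C)(C)C | intermediate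
10 | (3R,4R)-4,6-bis(tert-butyldimethylsilyloxy)-3-methylhexan-1-ol | OCC[C@@H](C)[C@@H](CCO[Si](C)(C)C(C)(C)C)O[Si](C)(C)C(C)(C)C | intermediate
11 | (3R,4R)-4,6-bis(tert-butyldimethylsilyloxy)-1-iodo-3-methylhexane | ICC[C@@H](C)[C@@H](CCO[Si](C)(C)C(C)(C)C)O[Si](C)(C)C(C)(C)C | intermediate
12 | (triisopropylsilyl)acetylene | C#C[Si](C(C)C)(C(C)C)C(C)C | starting material
13 | lithium (triisopropylsilyl)acetylide | [Li]C#C[Si](C(C)C)(C(C)C)C(C)C | intermediate
14 | (5R,6R)-6,8-bis(tert-butyldimethylsilyloxy)-5-methyl-1-(triisopropylsilyl)oct-1-yne | CC(C)[Si](C(C)C)(C(C)C)C#CCC[C@@H](C)[C@@H](CCO[Si](C)(C)C(C)(C)C)O[Si](C)(C)C(C)(C)C | intermediate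
15 | (3R,4R)-3-(tert-butyldimethylsilyloxy)-4-methyl-8-(triisopropylsilyl)oct-7-yn-1-ol | CC(C)[Si](C(C)C)(C(C)C)C#CCC[C@@H](C)[C@@H](CCO)O[Si](C)(C)C(C)(C)C | intermediate
16 | (3R,4R)-3-(tert-butyldimethylsilyloxy)-4-methyl-8-(triisopropylsilyl)oct-7-ynal | CC(C)[Si](C(C)C)(C(C)C)C#CCC[C@@H](C)[C@@H](CC=O)O[Si](C)(C)C(C)(C)C | intermediate
17 | 5-[(2R,3R)-2-(tert-butyldimethylsilyloxy)-3-methyl-7-(triisopropylsilyl)hept-6-yn-1-yl]-4-tosyl-4,5-dihydrooxazole (ring carbons 4 and 5 as a mixture) | CC(C)[Si](C(C)C)(C(C)C)C#CCC[C@@H](C)[C@@H](CC1OC=NC1S(=O)(=O)c1ccc(C)cc1)O[Si](C)(C)C(C)(C)C | intermediate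
18 | 5-[(2R,3R)-2-(tert-butyldimethylsilyloxy)-3-methyl-7-(triisopropylsilyl)hept-6-yn-1-yl]oxazole | CC(C)[Si](C(C)C)(C(C)C)C#CCC[C@@H](C)[C@@H](Cc1cnco1)O[Si](C)(C)C(C)(C)C | intermediate
19 | (2R,3R)-3-methyl-1-(oxazol-5-yl)-7-(triisopropylsilyl)hept-6-yn-2-ol | CC(C)[Si](C(C)C)(C(C)C)C#CCC[C@@H](C)[C@@H](Cc1cnco1)O | intermediate
20 | (2R,3R)-3-methyl-1-(oxazol-5-yl)hept-6-yn-2-ol | C#CCC[C@@H](C)[C@@H](Cc1cnco1)O | intermediate
21 | propargyl alcohol | C#CCO | starting material
22 | bromomagnesium (Z)-3-(bromomagnesio)-2-methylprop-2-en-1-olate | Br[Mg]/C=C(/C)CO[Mg]Br | intermediate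
23 | (Z)-3-iodo-2-methylprop-2-en-1-ol | OC/C(C)=C\I | intermediate
24 | (Z)-3-iodo-2-methylacrylaldehyde | O=C/C(C)=C\I | intermediate
25 | (Z)-3-iodo-2-methylacrylic acid | OC(=O)/C(C)=C\I | intermediate
26 | (Z)-3-iodo-2-methylacryloyl chloride | ClC(=O)/C(C)=C\I | intermediate
27 | (2R,3R)-3-methyl-1-(oxazol-5-yl)-7-(triisopropylsilyl)hept-6-yn-2-yl (Z)-3-iodo-2-methylacrylate | CC(C)[Si](C(C)C)(C(C)C)C#CCC[C@@H](C)[C@@H](Cc1cnco1)OC(=O)/C(C)=C\I | intermediate
28 | (2R,3R)-3-methyl-1-(oxazol-5-yl)-7-(triisopropylsilyl)hept-6-yn-2-yl (2Z,8R,9R)-9-hydroxy-2,8-dimethyl-10-(oxazol-5-yl)dec-2-en-4-ynoate | CC(C)[Si](C(C)C)(C(C)C)C#CCC[C@@H](C)[C@@H](Cc1cnco1)OC(=O)/C(C)=C\C#CCC[C@@H](C)[C@@H](Cc1cnco1)O | intermediate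
29 | (2R,3R)-3-methyl-1-(oxazol-5-yl)hept-6-yn-2-yl (2Z,8R,9R)-9-hydroxy-2,8-dimethyl-10-(oxazol-5-yl)dec-2-en-4-ynoate | C#CCC[C@@H](C)[C@@H](Cc1cnco1)OC(=O)/C(C)=C\C#CCC[C@@H](C)[C@@H](Cc1cnco1)O | intermediate
30 | (Z)-3-iodoacrylic acid | OC(=O)/C=C\I | starting material
31 | (2R,3R)-3-methyl-1-(oxazol-5-yl)hept-6-yn-2-yl (2Z,8R,9R)-9-[(Z)-3-iodoacryloyloxy]-2,8-dimethyl-10-(oxazol-5-yl)dec-2-en-4-ynoate | C#CCC[C@@H](C)[C@@H](Cc1cnco1)OC(=O)/C(C)=C\C#CCC[C@@H](C)[C@@H](Cc1cnco1)OC(=O)/C=C\I | intermediate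
32 | (3Z,9R,10R,13Z,19R,20R)-3,9,19-trimethyl-10,20-bis(oxazol-5-ylmethyl)-1,11-dioxacycloicosa-3,13-diene-5,15-diyne-2,12-dione | C/C1=C/C#CCC[C@@H](C)[C@@H](Cc2cnco2)OC(=O)/C=C\C#CCC[C@@H](C)[C@@H](Cc2cnco2)OC1=O | intermediate
33 | (3Z,5Z,9R,10R,13Z,15Z,19R,20R)-3,9,19-trimethyl-10,20-bis(oxazol-5-ylmethyl)-1,11-dioxacycloicosa-3,5,13,15-tetraene-2,12-dione (CNP0128396.1) | C/C1=C/C=C\CC[C@@H](C)[C@@H](Cc2cnco2)OC(=O)/C=C\C=C/CC[C@@H](C)[C@@H](Cc2cnco2)OC1=O | target

**Step count**

Total: 19 steps. Longest linear sequence: 15 steps (steps 1 to 9 and 14 to 19, from 1 to 33).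

**Steps most likely to fail**

Step 18. Chain growth between molecules and oxidative dimerisation of the terminal alkyne may outrun closure of a ring that has to hold two linear alkyne units. The fallback closes the ring at the ester C1–O bond of the unmethylated arm instead. It sets out from 29 and 30. Acid 30 is esterified with 2-(trimethylsilyl)ethanol (DIC, DMAP cat.) to 2-(trimethylsilyl)ethyl (Z)-3-iodoacrylate F1. F1 is joined to the terminal alkyne of 29 by intermolecular Sonogashira coupling (Pd(PPh3)4, CuI, iPr2NH) to give the hydroxy bis-enynoate 2-(trimethylsilyl)ethyl ester F2. Fluoride (TASF, DMF, 0 °C) should release the seco acid F3, and a Shiina macrolactonisation (2-methyl-6-nitrobenzoic anhydride, DMAP, toluene, high dilution) returns to the route at 32.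

Step 8. Base-induced loss of the β-silyloxy group or self-condensation of the enolisable aldehyde may compete with addition of the isocyanide anion. The fallback builds the oxazole at the ester oxidation level by the Schöllkopf method. It sets out from 16, which is oxidised (NaClO2, NaH2PO4, 2-methyl-2-butene) to (3R,4R)-3-(tert-butyldimethylsilyloxy)-4-methyl-8-(triisopropylsilyl)oct-7-ynoic acid F4 and methylated with TMSCHN2 (MeOH/toluene) to the methyl ester F5. Treatment at −78 °C with LiCH2NC (from methyl isocyanide and n-BuLi) acylates the reagent to the α-isocyano ketone F6, which is held as its lithium enolate and not isolated. The enolate oxygen closes onto the isocyanide carbon, and protonation on work-up gives the oxazole, coming back to the route at 18.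

Step 19. The twofold reduction may stall after the first alkyne, or the long exposure needed for the second alkyne in the rigid ring may erode the Z,Z-dienoates. The fallback separates the two reductions. It sets out from 28, whose conjugated alkyne is reduced with the same zinc couple to the (2Z,4Z)-dienoate F7; the silyl-capped, unconjugated alkyne is not activated and should stay. Desilylation (TBAF, AcOH) gives the terminal alkyne F8, and esterification with 30 (DIC, DMAP cat.) gives the iodoacrylate F9. Sonogashira ring closure as in step 18 gives the 20-membered dienoate–enynoate F10, which has a more flexible chain and only one ring alkyne. A single, short zinc reduction of F10 then comes back to the route at 33.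

**Further compounds**

F1 | step 18 | 2-(trimethylsilyl)ethyl (Z)-3-iodoacrylate | C[Si](C)(C)CCOC(=O)/C=C\I
F2 | step 18 | hydroxy bis-enynoate 2-(trimethylsilyl)ethyl ester (Sonogashira product of 29 and F1) | C[Si](C)(C)CCOC(=O)/C=C\C#CCC[C@@H](C)[C@@H](Cc1cnco1)OC(=O)/C(C)=C\C#CCC[C@@H](C)[C@@H](Cc1cnco1)O
F3 | step 18 | seco acid (free carboxylic acid of F2) | OC(=O)/C=C\C#CCC[C@@H](C)[C@@H](Cc1cnco1)OC(=O)/C(C)=C\C#CCC[C@@H](C)[C@@H](Cc1cnco1)O
F4 | step 8 | (3R,4R)-3-(tert-butyldimethylsilyloxy)-4-methyl-8-(triisopropylsilyl)oct-7-ynoic acid | CC(C)[Si](C(C)C)(C(C)C)C#CCC[C@@H](C)[C@@H](CC(=O)O)O[Si](C)(C)C(C)(C)C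
F5 | step 8 | methyl (3R,4R)-3-(tert-butyldimethylsilyloxy)-4-methyl-8-(triisopropylsilyl)oct-7-ynoate | CC(C)[Si](C(C)C)(C(C)C)C#CCC[C@@H](C)[C@@H](CC(=O)OC)O[Si](C)(C)C(C)(C)C
F6 | step 8 | (4R,5R)-4-(tert-butyldimethylsilyloxy)-1-isocyano-5-methyl-9-(triisopropylsilyl)non-8-yn-2-one | CC(C)[Si](C(C)C)(C(C)C)C#CCC[C@@H](C)[C@@H](CC(=O)C[N+]#[C-])O[Si](C)(C)C(C)(C)C
F7 | step 19 | (2R,3R)-3-methyl-1-(oxazol-5-yl)-7-(triisopropylsilyl)hept-6-yn-2-yl (2Z,4Z,8R,9R)-9-hydroxy-2,8-dimethyl-10-(oxazol-5-yl)deca-2,4-dienoate | CC(C)[Si](C(C)C)(C(C)C)C#CCC[C@@H](C)[C@@H](Cc1cnco1)OC(=O)/C(C)=C\C=C/CC[C@@H](C)[C@@H](Cc1cnco1)O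
F8 | step 19 | (2R,3R)-3-methyl-1-(oxazol-5-yl)hept-6-yn-2-yl (2Z,4Z,8R,9R)-9-hydroxy-2,8-dimethyl-10-(oxazol-5-yl)deca-2,4-dienoate | C#CCC[C@@H](C)[C@@H](Cc1cnco1)OC(=O)/C(C)=C\C=C/CC[C@@H](C)[C@@H](Cc1cnco1)O
F9 | step 19 | (2R,3R)-3-methyl-1-(oxazol-5-yl)hept-6-yn-2-yl (2Z,4Z,8R,9R)-9-[(Z)-3-iodoacryloyloxy]-2,8-dimethyl-10-(oxazol-5-yl)deca-2,4-dienoate | C#CCC[C@@H](C)[C@@H](Cc1cnco1)OC(=O)/C(C)=C\C=C/CC[C@@H](C)[C@@H](Cc1cnco1)OC(=O)/C=C\I
F10 | step 19 | (3Z,5Z,9R,10R,13Z,19R,20R)-3,9,19-trimethyl-10,20-bis(oxazol-5-ylmethyl)-1,11-dioxacycloicosa-3,5,13-trien-15-yne-2,12-dione | C/C1=C/C=C\CC[C@@H](C)[C@@H](Cc2cnco2)OC(=O)/C=C\C#CCC[C@@H](C)[C@@H](Cc2cnco2)OC1=O
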